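**Plan**
1. Retrosynthesis: the MOM ether on O7 is removed last. Ring C is then cut at O1–C8a and at C4–C4a, giving the ring A piece 10 (Br on C4a, F on C8a) and the (S)-β-hydroxy Weinreb amide 5, which already carries ring B and the chromene ring.
2. Feature used: C4a and C8a are neighbours on ring A. Br on C4a becomes the carbanion that takes C4. F on C8a lies next to H8, the only ring proton flanked by F and the O7 MOM group, so a C8–C8a aryne can be raised after the acylation and O1 closes the six-membered ring C on C8a.
3. Forward: 5 in three steps from nitrile 1 (Blaise reaction, transfer hydrogenation, amidation); 10 in three steps from phenol 6 (iodination, MOM ether, prenylation); union and closure of ring C, the only ring made, in one flask; MOM cleavage.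
4. Stereochemistry: the single stereocentre C2 is set by Noyori transfer hydrogenation (step 2) and kept, because the C2–O1 bond is never broken and C4 stays a masked hemiaminal until ring C is closed.

Key step: step 7

Remark on the chemistry: 1 and 6 are taken as catalogue compounds; atoms are numbered as in the chroman-4-one core of the target (O1, C2, C3, C4, C4a, C5 to C8, C8a; O7 on C7).

**Step 1**
Reactants: 1 2,2-dimethyl-2H-chromene-6-carbonitrile
Product: 3 ethyl 3-(2,2-dimethyl-2H-chromen-6-yl)-3-oxopropanoate, via zinc enaminate 2 (not isolated)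
Conditions: Zn (TMSCl-activated), BrCH2CO2Et (slow addition), THF, reflux; then 3 M HCl (aq.), 23 °C
Reagents that add atoms: ethyl bromoacetate, CCOC(=O)CBr; water, O
Why: Blaise reaction: the Reformatsky reagent formed in the flask should add to the nitrile carbon of 1 to give zinc enaminate 2, which aqueous acid hydrolyses to the β-keto ester, the chromene alkene being inert to organozinc reagents and to brief dilute acid.

**Step 2**
Reactants: 3 ethyl 3-(2,2-dimethyl-2H-chromen-6-yl)-3-oxopropanoate
Product: 4 ethyl (3S)-3-(2,2-dimethyl-2H-chromen-6-yl)-3-hydroxypropanoate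
Conditions: RuCl(p-cymene)[(S,S)-TsDPEN] (1 mol %), HCO2H–Et3N (5:2), DMF, 40 °C
Reagents that add atoms: none
Why: Noyori asymmetric transfer hydrogenation of an aryl β-keto ester: the (S,S)-TsDPEN catalyst should deliver hydride to the Re face of the aryl ketone (aryl group over the η6-arene, as for acetophenone), which sets the carbinol carbon (the future C2) as S and leaves the chromene alkene unreduced.

**Step 3**
Reactants: 4 ethyl (3S)-3-(2,2-dimethyl-2H-chromen-6-yl)-3-hydroxypropanoate
Product: 5 (3S)-3-(2,2-dimethyl-2H-chromen-6-yl)-3-hydroxy-N-methoxy-N-methylpropanamide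
Conditions: MeNH(OMe)·HCl, i-PrMgCl, THF, −20 → 0 °C
Reagents that add atoms: N,O-dimethylhydroxylamine hydrochloride, CNOC.Cl
Why: Weinreb amide formation by aminolysis of the ester with the magnesium amide of N,O-dimethylhydroxylamine; the β-hydroxyl is carried as its magnesium alkoxide at low temperature and the stereocentre is not touched.

**Step 4**
Reactants: 6 4-bromo-3-fluorophenol
Product: 7 4-bromo-5-fluoro-2-iodophenol
Conditions: NIS, TsOH·H2O (10 mol %), MeCN, 0 → 23 °C
Reagents that add atoms: N-iodosuccinimide, O=C1CCC(=O)N1I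
Why: Electrophilic aromatic iodination of a phenol: the para position is blocked by Br, and of the two ortho positions the unhindered one para to F should react in preference to the one squeezed between OH and F.

**Step 5**
Reactants: 7 4-bromo-5-fluoro-2-iodophenol
Product: 8 1-bromo-2-fluoro-5-iodo-4-(methoxymethoxy)benzene
Conditions: MOMCl, i-Pr2NEt, CH2Cl2, 0 → 23 °C
Reagents that add atoms: chloromethyl methyl ether, COCCl
Why: O-alkylation of the phenol (MOM ether formation); the MOM group protects O7 against the organometallic steps and later helps acidify H8.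

**Step 6**
Reactants: 8 1-bromo-2-fluoro-5-iodo-4-(methoxymethoxy)benzene
Product: 10 1-bromo-2-fluoro-4-(methoxymethoxy)-5-(3-methylbut-2-en-1-yl)benzene, via aryl Grignard 9 (not isolated)
Conditions: i-PrMgCl·LiCl, THF, −40 °C; then prenyl bromide, Li2CuCl4 (3 mol %), −40 → 0 °C
Reagents that add atoms: 1-bromo-3-methylbut-2-ene, CC(C)=CCBr
Why: Iodine–magnesium exchange should be far faster at the iodide ortho to the MOM ether than at the bromide, and the Li2CuCl4-catalysed Grignard–allyl halide coupling of 9 should attack the unhindered primary carbon of prenyl bromide to give the linear prenyl group.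

**Step 7**
Reactants: 10 1-bromo-2-fluoro-4-(methoxymethoxy)-5-(3-methylbut-2-en-1-yl)benzene; 5 (3S)-3-(2,2-dimethyl-2H-chromen-6-yl)-3-hydroxy-N-methoxy-N-methylpropanamide
Product: 16 (2S)-2-(2,2-dimethyl-2H-chromen-6-yl)-7-(methoxymethoxy)-6-(3-methylbut-2-en-1-yl)-2,3-dihydro-4H-chromen-4-one, via aryllithium 11 (not isolated), via sodium alkoxide 12 (not isolated), via hemiaminal dianion 13 (not isolated), via aryne 14 (not isolated), via cyclised hemiaminal 15 (not isolated)
Conditions: 10, t-BuLi (2 equiv), THF, −78 °C; then 12 (from 5, NaH, THF, 0 °C), −78 °C; then LiTMP (1.2 equiv), −78 → 0 °C; then aq. NH4Cl, 0 °C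
Reagents that add atoms: none
Why: Proposed new method: bromine–lithium exchange on 10 gives the ortho-fluoroaryllithium 11, which adds to the amide carbonyl of sodium alkoxide 12 to form C4–C4a and stops at the chelated N-methoxy-N-methyl hemiaminal 13 as in a Weinreb ketone synthesis; LiTMP then removes H8, loss of LiF gives the C8–C8a aryne 14, and the tethered alkoxide O1 adds to C8a to form O1–C8a (15), after which the quench protonates C8 and releases the C4 ketone. The closest known reaction types are the Weinreb acylation of aryllithiums and the classical ring closure of tethered alkoxides onto arynes made by ortho-lithiation of fluoroarenes; their union in one flask on a hemiaminal dianion is the untested part. Ring C is the only ring closed, by a 6-exo-dig addition of O1 in the plane of the aryne. No new stereocentre is formed: C2 comes from 5 with its C–O bond intact, and because C4 stays a hemiaminal until the buffered quench, neither retro-aldol cleavage nor E1cB opening of the flavanone can scramble it. The step needs exchange before deprotonation (t-BuLi at −78 °C), lithiation at C8 only (H8 is the one proton flanked by F and the MOM ether), and attack at C8a rather than C8 (fixed by the tether length and by the MOM ether on C7, which polarises a 3-alkoxyaryne for attack at the distal carbon).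

**Step 8**
Reactants: 16 (2S)-2-(2,2-dimethyl-2H-chromen-6-yl)-7-(methoxymethoxy)-6-(3-methylbut-2-en-1-yl)-2,3-dihydro-4H-chromen-4-one
Product: 17 Dinklagin A, (2S)-2-(2,2-dimethyl-2H-chromen-6-yl)-7-hydroxy-6-(3-methylbut-2-en-1-yl)-2,3-dihydro-4H-chromen-4-one
Conditions: 3 M HCl (aq.), MeOH–THF, 23 → 40 °C
Reagents that add atoms: none
Why: Acid-catalysed acetal exchange (MOM cleavage) in methanol should free the O7 hydroxyl, the C2 stereocentre being stable to dilute acid and the mild temperature limiting attack of the new phenol on the prenyl group.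

**Compound list**
1 | 2,2-dimethyl-2H-chromene-6-carbonitrile | CC1(C)C=Cc2cc(C#N)ccc2O1 | starting material
2 | ethyl 3-[(bromozincio)amino]-3-(2,2-dimethyl-2H-chromen-6-yl)prop-2-enoate (zinc enaminate) | CCOC(=O)C=C(N[Zn]Br)c1ccc2OC(C)(C)C=Cc2c1 | intermediate (not isolated)
3 | ethyl 3-(2,2-dimethyl-2H-chromen-6-yl)-3-oxopropanoate | CCOC(=O)CC(=O)c1ccc2OC(C)(C)C=Cc2c1 | intermediate
4 | ethyl (3S)-3-(2,2-dimethyl-2H-chromen-6-yl)-3-hydroxypropanoate | CCOC(=O)C[C@H](O)c1ccc2OC(C)(C)C=Cc2c1 | intermediate
5 | (3S)-3-(2,2-dimethyl-2H-chromen-6-yl)-3-hydroxy-N-methoxy-N-methylpropanamide | CON(C)C(=O)C[C@H](O)c1ccc2OC(C)(C)C=Cc2c1 | intermediate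
6 | 4-bromo-3-fluorophenol | Oc1ccc(Br)c(F)c1 | starting material
7 | 4-bromo-5-fluoro-2-iodophenol | Oc1cc(F)c(Br)cc1I | intermediate
8 | 1-bromo-2-fluoro-5-iodo-4-(methoxymethoxy)benzene | COCOc1cc(F)c(Br)cc1I | intermediate
9 | [4-bromo-5-fluoro-2-(methoxymethoxy)phenyl]magnesium chloride | COCOc1cc(F)c(Br)cc1[Mg]Cl | intermediate (not isolated)
10 | 1-bromo-2-fluoro-4-(methoxymethoxy)-5-(3-methylbut-2-en-1-yl)benzene | COCOc1cc(F)c(Br)cc1CC=C(C)C | intermediate
11 | [2-fluoro-4-(methoxymethoxy)-5-(3-methylbut-2-en-1-yl)phenyl]lithium | COCOc1cc(F)c([Li])cc1CC=C(C)C | intermediate (not isolated)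
12 | sodium alkoxide of 5 | CON(C)C(=O)C[C@H](O[Na])c1ccc2OC(C)(C)C=Cc2c1 | intermediate (not isolated)
13 | open-chain hemiaminal dianion: adduct of 11 to the amide carbonyl of 12, O–Li at C4, O–Na at C2 (S), either configuration at C4 | CON(C)C(O[Li])(C[C@H](O[Na])c1ccc2OC(C)(C)C=Cc2c1)c1cc(CC=C(C)C)c(OCOC)cc1F | intermediate (not isolated)
14 | C8–C8a aryne derived from 13 by loss of H8 and fluoride | CON(C)C(O[Li])(C[C@H](O[Na])c1ccc2OC(C)(C)C=Cc2c1)C1=CC(CC=C(C)C)=C(OCOC)C#C1 | intermediate (not isolated)
15 | cyclised hemiaminal: (2S)-chroman with O–Li and N(OMe)Me on C4 and the metal on C8 | CC(C)=CCc1cc2c(c([Na])c1OCOC)O[C@H](c1ccc3c(c1)C=CC(C)(C)O3)CC2(O[Li])N(C)OC | intermediate (not isolated)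
16 | (2S)-2-(2,2-dimethyl-2H-chromen-6-yl)-7-(methoxymethoxy)-6-(3-methylbut-2-en-1-yl)-2,3-dihydro-4H-chromen-4-one | CC(C)=CCc1cc2c(cc1OCOC)O[C@H](c1ccc3c(c1)C=CC(C)(C)O3)CC2=O | intermediate
17 | Dinklagin A, (2S)-2-(2,2-dimethyl-2H-chromen-6-yl)-7-hydroxy-6-(3-methylbut-2-en-1-yl)-2,3-dihydro-4H-chromen-4-one | CC(C)=CCc1cc2c(cc1O)O[C@H](c1ccc3c(c1)C=CC(C)(C)O3)CC2=O | target

**Totals**
Total step count: 8. Longest linear sequence: 5 steps (steps 1, 2, 3, 7, 8 or steps 4, 5, 6, 7, 8).

**Steps most likely to fail**

1. Step 7. Aryllithium 11 may lose LiF before it meets the amide, which would give the wrong aryne across C4a–C8a. The lithium may also migrate from C4a to C8, or aryne 14 may be captured by the amide base instead of by O1. Fallback with known chemistry, setting out from 10 and returning at 16: bromine–lithium exchange on 10 and acylation with N-methoxy-N-methylacetamide should give 1-[2-fluoro-4-(methoxymethoxy)-5-(3-methylbut-2-en-1-yl)phenyl]ethan-1-one F1. Claisen condensation with ethyl formate (NaH, THF) and heating of the sodium enolate in DMF should close the pyranone ring by intramolecular SNAr at the ketone-activated C–F bond, giving 7-(methoxymethoxy)-6-(3-methylbut-2-en-1-yl)-4H-chromen-4-one F2. Rhodium-catalysed asymmetric 1,4-addition (Hayashi–Miyaura reaction; [Rh(OH)(cod)]2, electron-poor atropisomeric bisphosphine, toluene–H2O) of (2,2-dimethyl-2H-chromen-6-yl)boronic acid F3 should then set C2 and give 16. F3 would be made from commercial 6-bromo-2,2-dimethyl-2H-chromene by lithiation and borylation, and the ligand antipode used is the one that leads to the 2S product.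

2. Step 6. The aryl nucleophile may attack the tertiary γ-carbon of prenyl bromide (reverse-prenyl isomer), or the exchange may not fully discriminate iodide from bromide. Fallback setting out from 8 and returning at 10: the same iodine–magnesium exchange followed by allyl bromide, for which both ends of the electrophile are equivalent, should give 1-bromo-2-fluoro-4-(methoxymethoxy)-5-(prop-2-en-1-yl)benzene F4. Cross-metathesis of F4 with 2-methylbut-2-ene (second-generation Grubbs catalyst, 40 °C) should then give 10.

3. Step 8. Acid may promote ring closure of the prenyl group onto the freed O7 hydroxyl, or addition of methanol to the chromene alkene. Fallback setting out from 16 and returning at 17: TESOTf with 2,2′-bipyridyl in CH2Cl2 at 0 °C should exchange the aryl MOM ether for a silyl ether without protic acid, giving (2S)-2-(2,2-dimethyl-2H-chromen-6-yl)-6-(3-methylbut-2-en-1-yl)-7-[(triethylsilyl)oxy]-2,3-dihydro-4H-chromen-4-one F5. Buffered fluoride (TBAF–AcOH, THF, 0 °C) should then free the phenol to give 17.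

**Further compounds**
F1 | step 7 | 1-[2-fluoro-4-(methoxymethoxy)-5-(3-methylbut-2-en-1-yl)phenyl]ethan-1-one | CC(=O)c1cc(CC=C(C)C)c(OCOC)cc1F
F2 | step 7 | 7-(methoxymethoxy)-6-(3-methylbut-2-en-1-yl)-4H-chromen-4-one | O=c1ccoc2cc(OCOC)c(CC=C(C)C)cc12
F3 | step 7 | (2,2-dimethyl-2H-chromen-6-yl)boronic acid | OB(O)c1ccc2OC(C)(C)C=Cc2c1
F4 | step 6 | 1-bromo-2-fluoro-4-(methoxymethoxy)-5-(prop-2-en-1-yl)benzene | COCOc1cc(F)c(Br)cc1CC=C
F5 | step 8 | (2S)-2-(2,2-dimethyl-2H-chromen-6-yl)-6-(3-methylbut-2-en-1-yl)-7-[(triethylsilyl)oxy]-2,3-dihydro-4H-chromen-4-one | CC(C)=CCc1cc2c(cc1O[Si](CC)(CC)CC)O[C@H](c1ccc3c(c1)C=CC(C)(C)O3)CC2=O
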